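**Plan**
1. Retrosynthetic cuts, in order: the C1 acid back to a protected alcohol; the C8–C9 bond (sp3–sp2 Suzuki–Miyaura), which parts the bicycle from the dioxane; the O1–O2 bond; the two O–N bonds of a bis(aminooxy) precursor; the C2–C3 bond (crotylboration); in the bicycle, the bond from C10 to the ring-B CH2 that hangs on ring A.
2. Enabling feature: in the 1,2-dioxane ring (O1, O2, C3, C4, C5, C6) both stereocentres, C3 and C6, are oxygen-bearing carbons in a 1,4 relation. A C3,C6-diol therefore already holds every ring atom, and only O1–O2 is missing, a bond that can form without breaking any C–O bond.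
3. C3–C8 plus the C6 methyl are the carbons of (R)-linalool after loss of its isopropylidene end, with the tertiary C6–O centre included.
4. Dioxane branch, forward: linalool, C3 aldehyde, anti crotylboration (brings C1, C2 and the C2 methyl), 3,6-diol, 3,6-bis(aminooxy) compound, then oxidative loss of N2 closes the dioxane, the only ring made on this branch.
5. Bicycle branch, forward: ring A is bought as 2,2-dimethylcyclohexanone and ring B is closed by copper-catalysed borylative cyclisation of a terminal alkyne onto an allylic phosphate. The halves are then joined at C8–C9 and C1 is raised to the acid.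
6. Stereochemistry: C6 comes from (R)-linalool with retention throughout. C2 and C3 come from the E-crotyl geometry and the Ipc ligands. The Z C9=C10 alkene comes from syn borylcupration and retention in both C–C couplings, because the two CH2 flanks of C10 are too alike for a selective olefination.

Key step: step 10

Assumption: target numbering is used throughout (C1 carboxyl, C2–C8 along the chain, C9=C10 the exocyclic alkene, ring A the gem-dimethyl ring, ring B the ring holding C10). CIP letters of intermediates differ from those of the target only where substituent ranks change. Any (S)-linalool in the commercial material would appear after step 5 as a diastereomer and be removed by chromatography.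

**Step 1**
Reactants: 1 (R)-(−)-linalool
Product: 2 (R)-triethyl[(3,7-dimethylocta-1,6-dien-3-yl)oxy]silane
Conditions: TESOTf, 2,6-lutidine, CH2Cl2, −78 to 0 °C
Reagents that add atoms: triethylsilyl trifluoromethanesulfonate, CC[Si](CC)(CC)OS(=O)(=O)C(F)(F)F
Why: Silyl triflate silylation of a hindered tertiary alcohol forms only an O–Si bond, so the C6 centre is untouched, and the ether later stops the C3 aldehyde from closing onto the C6 oxygen as a lactol.

**Step 2**
Reactants: 2 linalool triethylsilyl ether
Product: 4 (R)-3,7-dimethyl-3-(triethylsilyloxy)oct-6-en-1-ol, via alkylborane 3 (not isolated)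
Conditions: 9-BBN (1.2 equiv), THF, 0 °C to rt; then NaOH, H2O2, 0 °C
Reagents that add atoms: hydrogen peroxide, OO; 9-borabicyclo[3.3.1]nonane, B1C2CCCC1CCC2 (its boron and ring stay only in 3)
Why: Hydroboration–oxidation with the bulky dialkylborane picks the monosubstituted vinyl group over the trisubstituted alkene, places boron on the terminal carbon C8, and alkaline peroxide swaps it for hydroxyl with no change at C6.

**Step 3**
Reactants: 4 primary alcohol
Product: 5 (R)-tert-butyl{[3,7-dimethyl-3-(triethylsilyloxy)oct-6-en-1-yl]oxy}diphenylsilane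
Conditions: TBDPSCl, imidazole, DMF, rt
Reagents that add atoms: tert-butyl(chloro)diphenylsilane, CC(C)(C)[Si](Cl)(c1ccccc1)c1ccccc1
Why: Standard silylation of a primary alcohol gives an ether that resists ozone, alkaline peroxide and dilute acid, cannot profitably migrate to the tertiary C6 alkoxide of step 9, and carries no hydrogen that a C6 oxyl radical could reach in step 10.

**Step 4**
Reactants: 5 bis-silyl ether
Product: 7 (R)-6-(tert-butyldiphenylsilyloxy)-4-methyl-4-(triethylsilyloxy)hexanal, via ozonide 6 (not isolated)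
Conditions: O3, CH2Cl2, −78 °C; then Me2S, −78 °C to rt
Reagents that add atoms: ozone, [O-][O+]=O
Why: Ozonolysis with reductive work-up cleaves the only remaining alkene, shedding the isopropylidene carbons as acetone and leaving C3 as the aldehyde.

**Step 5**
Reactants: 7 aldehyde; 8 trans-but-2-ene
Product: 11 (3R,4S,7R)-9-(tert-butyldiphenylsilyloxy)-3,7-dimethyl-7-(triethylsilyloxy)non-1-en-4-ol, via crotylborane 9 (not isolated), via borinate ester 10 (not isolated)
Conditions: 8, n-BuLi, KOt-Bu, THF, −78 to −45 °C; (+)-Ipc2BOMe, −78 °C; BF3·OEt2; 7, −78 °C; then NaOH, H2O2, 0 °C to rt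
Reagents that add atoms: trans-but-2-ene 8, C/C=C/C; (+)-B-methoxydiisopinocampheylborane, COB([C@H]1C[C@H]2C[C@@H]([C@@H]1C)C2(C)C)[C@H]1C[C@H]2C[C@@H]([C@@H]1C)C2(C)C (its boron and terpene groups stay only in 9 and 10)
Why: Brown crotylboration runs through a closed chair transition state in which the E-crotyl geometry gives the anti C2/C3 relation and the isopinocampheyl groups of the (−)-α-pinene series direct attack to the aldehyde face that makes C3 (S), while the remote C6 centre has no say, so any mismatch shows up as a separable diastereomer.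

**Step 6**
Reactants: 11 homoallylic alcohol
Product: 14 (2R,3S,6R)-8-(tert-butyldiphenylsilyloxy)-2,6-dimethyloctane-1,3,6-triol, via ozonide 12 (not isolated), via silyl diol 13 (not isolated)
Conditions: O3, CH2Cl2, −78 °C; NaBH4, MeOH, −78 to 0 °C; then 1 M HCl, rt
Reagents that add atoms: ozone, [O-][O+]=O
Why: Ozonolysis with borohydride work-up turns the vinyl group into the C1 hydroxymethyl group without touching C2 or C3, and the acidic quench hydrolyses the labile triethylsilyl ether while the tert-butyldiphenylsilyl ether stays.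

**Step 7**
Reactants: 14 triol
Product: 15 (2R,3S,6R)-8-(tert-butyldiphenylsilyloxy)-2,6-dimethyl-1-(trityloxy)octane-3,6-diol
Conditions: TrCl, Et3N, DMAP (5 mol %), CH2Cl2, rt
Reagents that add atoms: trityl chloride, ClC(c1ccccc1)(c1ccccc1)c1ccccc1
Why: Tritylation selects the primary alcohol on steric grounds, and the trityl ether is inert to strong base, has no hydrogen on its oxygen-bound carbon, and cannot move to the neighbouring C3 alkoxide in step 9 as a silyl group could.

**Step 8**
Reactants: 16 2,2,4,4-tetramethylpentan-3-imine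
Product: 17 3,3-di-tert-butyloxaziridine
Conditions: mCPBA, CH2Cl2, 0 °C
Reagents that add atoms: 3-chloroperbenzoic acid, O=C(OO)c1cccc(Cl)c1
Why: Peracid oxidation of an N–H ketimine is the standard route to the N–H oxaziridine, and the two tert-butyl groups make it stable enough to store.

**Step 9**
Reactants: 15 diol; 17 3,3-di-tert-butyloxaziridine
Product: 18 (2R,3S,6R)-3,6-bis(aminooxy)-8-(tert-butyldiphenylsilyloxy)-2,6-dimethyl-1-(trityloxy)octane
Conditions: KH (3 equiv), THF/DMPU, 0 °C; 17 (4 equiv), −40 °C to rt; H2O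
Reagents that add atoms: 3,3-di-tert-butyloxaziridine 17, CC(C)(C)C1(NO1)C(C)(C)C (both nitrogen atoms)
Why: In this electrophilic amination of alkoxides each potassium alkoxide attacks the nitrogen of the N–H oxaziridine and expels di-tert-butyl ketone, which is too hindered to condense with the new O–NH2 groups, and because only O–N bonds form both carbinol centres keep their configuration.

**Step 10**
Reactants: 18 bis(aminooxy) compound; 19 (diacetoxyiodo)benzene
Product: 23 (3S,6R)-6-[2-(tert-butyldiphenylsilyloxy)ethyl]-6-methyl-3-[(2R)-1-(trityloxy)propan-2-yl]-1,2-dioxane, via cyclic dialkoxyhydrazine 20 (not isolated), via cyclic hyponitrite 21 (not isolated), via dioxyl biradical 22 (not isolated)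
Conditions: 19 (2.2 equiv, slow addition), CH2Cl2 (0.005 M), −40 °C to rt, dark
Reagents that add atoms: none
Why: Proposed new method: the trivalent-iodine reagent oxidises one O–NH2 group to an electrophilic N-iodanyl species that the second O–NH2 nitrogen, held close by the C4–C5 tether, captures to give the cyclic 1,2-dialkoxyhydrazine 20, and a second equivalent dehydrogenates 20 to the eight-membered hyponitrite 21, whose N=N bond is forced to be cis. Cis-hyponitrites are far less stable than the trans esters, so 21 should expel N2 at or below room temperature and leave the spin-paired 1,4-dioxyl biradical 22, which closes the six-membered 1,2-dioxane by direct O–O radical combination, overall an eight-to-six ring contraction. The nearest known reaction types are the oxidation of O-alkylhydroxylamines to dialkyl hyponitrites, the minor in-cage coupling of the alkoxyl pairs born from such esters to dialkyl peroxides, and the contraction of cyclic azo compounds on loss of N2. No stereocentre is made and no C–O bond is broken, so C3 and C6 pass from 18 to 23 unchanged. What the step needs is a rate selectivity: O–O collapse has to beat beta-scission at the tertiary C6 oxyl, transfer of the C3 hydrogen to the C6 oxyl (ketol formation), escape to solvent and intermolecular N–N coupling. The substrate helps because the two oxyls are born as a singlet pair on the same side of the departing N2 and cannot diffuse apart, the quaternary C6 favours the folded conformer, the trityl and silyl ethers put no hydrogen within 1,5- or 1,6-reach, no alkene is present to intercept nitrogen-centred intermediates, and high dilution with slow addition of 19 disfavours oligomers.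

**Step 11**
Reactants: 23 dioxane
Product: 24 (3S,6R)-6-(2-hydroxyethyl)-6-methyl-3-[(2R)-1-(trityloxy)propan-2-yl]-1,2-dioxane
Conditions: TBAF, AcOH (1:1), THF, 0 °C to rt
Reagents that add atoms: none
Why: Fluoride-induced desilylation, buffered with acetic acid so that no free alkoxide or hydroxide can attack the C3–H of the peroxide, leaves the trityl ether and the O–O bond alone.

**Step 12**
Reactants: 24 C8 alcohol
Product: 25 (3S,6R)-6-(2-bromoethyl)-6-methyl-3-[(2R)-1-(trityloxy)propan-2-yl]-1,2-dioxane
Conditions: CBr4, PPh3, 2,6-lutidine, CH2Cl2, 0 °C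
Reagents that add atoms: carbon tetrabromide, BrC(Br)(Br)Br
Why: Appel bromination converts the primary alcohol under neutral conditions, the phosphine being tied up by CBr4 before it can attack the hindered dialkyl peroxide.

**Step 13**
Reactants: 26 2,2-dimethylcyclohexanone
Product: 27 methyl 3,3-dimethyl-2-oxocyclohexane-1-carboxylate
Conditions: NaH (2.2 equiv), (MeO)2CO, THF, reflux; aq HCl
Reagents that add atoms: dimethyl carbonate, COC(=O)OC
Why: Claisen-type C-acylation of the ketone enolate can occur only at the single enolisable alpha-carbon, away from the quaternary centre.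

**Step 14**
Reactants: 27 beta-keto ester
Product: 28 methyl 3,3-dimethyl-2-(trifluoromethylsulfonyloxy)cyclohex-1-ene-1-carboxylate
Conditions: NaH, Et2O, 0 °C; Tf2O, 0 °C
Reagents that add atoms: trifluoromethanesulfonic anhydride, O=S(=O)(OS(=O)(=O)C(F)(F)F)C(F)(F)F
Why: O-sulfonylation of the only possible enolate gives the tetrasubstituted enol triflate, which fixes the ring-A double bond between the carbon next to the gem-dimethyl group and the ester-bearing carbon.

**Step 15**
Reactants: 28 enol triflate; 29 (4-bromobut-1-yn-1-yl)trimethylsilane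
Product: 31 methyl 3,3-dimethyl-2-[4-(trimethylsilyl)but-3-yn-1-yl]cyclohex-1-ene-1-carboxylate, via alkylzinc bromide 30 (not isolated)
Conditions: 29, Zn, LiCl, THF, 50 °C; then 28, PdCl2(dppf) (5 mol %), THF, 50 °C
Reagents that add atoms: zinc, [Zn] (stays only in 30)
Why: In this Negishi coupling direct zinc insertion gives a homopropargylic zinc reagent that tolerates the ester, and the electron-poor enol triflate adds readily to zerovalent palladium bearing the wide-bite-angle diphosphine, which favours reductive elimination over beta-hydride loss despite the neighbouring quaternary carbon.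

**Step 16**
Reactants: 31 silyl alkyne
Product: 32 methyl 2-(but-3-yn-1-yl)-3,3-dimethylcyclohex-1-ene-1-carboxylate
Conditions: K2CO3 (20 mol %), MeOH, rt
Reagents that add atoms: none
Why: Methanolysis of the alkynyl C–Si bond under catalytic carbonate frees the terminal alkyne, and in methanol the methyl ester cannot change.

**Step 17**
Reactants: 32 alkynyl ester
Product: 33 [2-(but-3-yn-1-yl)-3,3-dimethylcyclohex-1-en-1-yl]methanol
Conditions: i-Bu2AlH (2.5 equiv), CH2Cl2, −78 °C; aq potassium sodium tartrate
Reagents that add atoms: none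
Why: Hydride reduction of the conjugated ester by i-Bu2AlH at low temperature proceeds by 1,2-addition to the allylic alcohol and is too cold for hydroalumination of the alkyne.

**Step 18**
Reactants: 33 allylic alcohol
Product: 34 [2-(but-3-yn-1-yl)-3,3-dimethylcyclohex-1-en-1-yl]methyl diethyl phosphate
Conditions: ClP(O)(OEt)2, pyridine, DMAP (5 mol %), CH2Cl2, 0 °C
Reagents that add atoms: diethyl chlorophosphate, CCOP(=O)(Cl)OCC
Why: Phosphorylation of the primary allylic alcohol gives a leaving group that is reactive towards organocopper species yet less prone to ionise than the corresponding halide.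

**Step 19**
Reactants: 34 allylic phosphate; 35 bis(pinacolato)diboron
Product: 36 2-{(Z)-[5,5-dimethyl-3,4,5,6,7,8-hexahydronaphthalen-2(1H)-ylidene]methyl}-4,4,5,5-tetramethyl-1,3,2-dioxaborolane
Conditions: CuCl (10 mol %), Xantphos (10 mol %), KOt-Bu (1.2 equiv), THF, rt
Reagents that add atoms: bis(pinacolato)diboron 35, CC1(C)OB(OC1(C)C)B1OC(C)(C)C(C)(C)O1
Why: In this copper-catalysed borylative cyclisation (intramolecular alkylboration of a terminal alkyne) the boryl-copper species adds syn with boron on the terminal carbon C9 and copper on C10, and the alkenyl-copper then displaces the allylic phosphate at the CH2 on ring A with retention, six being the only ring size within reach, so boron ends cis to that CH2 and the Z alkene is fixed by constitution rather than by a steric bias.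

**Step 20**
Reactants: 25 C8 bromide; 36 alkenyl boronate
Product: 37 (3S,6S)-6-{(3Z)-3-[5,5-dimethyl-3,4,5,6,7,8-hexahydronaphthalen-2(1H)-ylidene]propyl}-6-methyl-3-[(2R)-1-(trityloxy)propan-2-yl]-1,2-dioxane
Conditions: Pd(OAc)2 (5 mol %), P(t-Bu)2Me·HBF4 (10 mol %), KOt-Bu (3 equiv), t-AmOH, rt
Reagents that add atoms: none
Why: In this Suzuki–Miyaura coupling of an unactivated primary alkyl bromide an electron-rich bulky trialkylphosphine lets zerovalent palladium insert into the C8–Br bond and outrun beta-hydride elimination, tert-butoxide turns the pinacol boronate into the transferring borate, the alkenyl group is handed over with retention so the Z geometry of 36 becomes that of the target, and hindered dialkyl peroxides are known to survive palladium-catalysed couplings.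

**Step 21**
Reactants: 37 coupled trityl ether
Product: 38 (2R)-2-[(3S,6S)-6-{(3Z)-3-[5,5-dimethyl-3,4,5,6,7,8-hexahydronaphthalen-2(1H)-ylidene]propyl}-6-methyl-1,2-dioxan-3-yl]propan-1-ol
Conditions: p-TsOH·H2O (10 mol %), MeOH/CH2Cl2, 0 °C to rt
Reagents that add atoms: none
Why: Acid-catalysed solvolysis of the trityl ether goes through the stabilised trityl cation under conditions too mild to protonate the tri- and tetrasubstituted alkenes or to harm the peroxide.

**Step 22**
Reactants: 38 primary alcohol; 19 (diacetoxyiodo)benzene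
Product: 40 (2S)-2-[(3S,6S)-6-{(3Z)-3-[5,5-dimethyl-3,4,5,6,7,8-hexahydronaphthalen-2(1H)-ylidene]propyl}-6-methyl-1,2-dioxan-3-yl]propanoic acid, via aldehyde 39 (not isolated)
Conditions: TEMPO (20 mol %), 19 (2.5 equiv), MeCN/pH 7 buffer, 0 °C to rt
Reagents that add atoms: water, O
Why: Oxoammonium-catalysed oxidation (TEMPO with a trivalent-iodine co-oxidant in aqueous acetonitrile) takes the primary alcohol through the aldehyde hydrate to the acid near neutral pH, which spares the alkenes and the peroxide and gives the C2 centre of the transient aldehyde little time to epimerise or to eliminate the C3 peroxy oxygen.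

**Compound list**
1 | (R)-(−)-linalool | CC(C)=CCC[C@](C)(C=C)O | starting material
2 | (R)-linalool triethylsilyl ether | CC(C)=CCC[C@](C)(C=C)O[Si](CC)(CC)CC | intermediate
3 | B-alkyl-9-BBN adduct of 2 (boron on C8) | CC(C)=CCC[C@](C)(CCB1C2CCCC1CCC2)O[Si](CC)(CC)CC | intermediate
4 | (R)-3,7-dimethyl-3-(triethylsilyloxy)oct-6-en-1-ol | CC(C)=CCC[C@](C)(CCO)O[Si](CC)(CC)CC | intermediate
5 | (R)-1-(tert-butyldiphenylsilyloxy)-3,7-dimethyl-3-(triethylsilyloxy)oct-6-ene | CC(C)=CCC[C@](C)(CCO[Si](c1ccccc1)(c1ccccc1)C(C)(C)C)O[Si](CC)(CC)CC | intermediate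
6 | secondary ozonide (1,2,4-trioxolane) of 5 | CC1(C)OOC(CC[C@](C)(CCO[Si](c2ccccc2)(c2ccccc2)C(C)(C)C)O[Si](CC)(CC)CC)O1 | intermediate
7 | (R)-6-(tert-butyldiphenylsilyloxy)-4-methyl-4-(triethylsilyloxy)hexanal | O=CCC[C@](C)(CCO[Si](c1ccccc1)(c1ccccc1)C(C)(C)C)O[Si](CC)(CC)CC | intermediate
8 | trans-but-2-ene | C/C=C/C | starting material
9 | (E)-crotyldiisopinocampheylborane, (−)-α-pinene series | C/C=C/CB([C@H]1C[C@H]2C[C@@H]([C@@H]1C)C2(C)C)[C@H]1C[C@H]2C[C@@H]([C@@H]1C)C2(C)C | intermediate
10 | diisopinocampheylborinate ester of 11 | C[C@H](C=C)[C@@H](OB([C@H]1C[C@H]2C[C@@H]([C@@H]1C)C2(C)C)[C@H]1C[C@H]2C[C@@H]([C@@H]1C)C2(C)C)CC[C@](C)(CCO[Si](c1ccccc1)(c1ccccc1)C(C)(C)C)O[Si](CC)(CC)CC | intermediate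
11 | (3R,4S,7R)-9-(tert-butyldiphenylsilyloxy)-3,7-dimethyl-7-(triethylsilyloxy)non-1-en-4-ol (anti) | C[C@H](C=C)[C@@H](O)CC[C@](C)(CCO[Si](c1ccccc1)(c1ccccc1)C(C)(C)C)O[Si](CC)(CC)CC | intermediate
12 | terminal ozonide (1,2,4-trioxolane) of 11 | C[C@H](C1OCOO1)[C@@H](O)CC[C@](C)(CCO[Si](c1ccccc1)(c1ccccc1)C(C)(C)C)O[Si](CC)(CC)CC | intermediate
13 | (2R,3S,6R)-8-(tert-butyldiphenylsilyloxy)-2,6-dimethyl-6-(triethylsilyloxy)octane-1,3-diol | C[C@H](CO)[C@@H](O)CC[C@](C)(CCO[Si](c1ccccc1)(c1ccccc1)C(C)(C)C)O[Si](CC)(CC)CC | intermediate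
14 | (2R,3S,6R)-8-(tert-butyldiphenylsilyloxy)-2,6-dimethyloctane-1,3,6-triol | C[C@H](CO)[C@@H](O)CC[C@](C)(CCO[Si](c1ccccc1)(c1ccccc1)C(C)(C)C)O | intermediate
15 | (2R,3S,6R)-8-(tert-butyldiphenylsilyloxy)-2,6-dimethyl-1-(trityloxy)octane-3,6-diol | C[C@H](COC(c1ccccc1)(c1ccccc1)c1ccccc1)[C@@H](O)CC[C@](C)(CCO[Si](c1ccccc1)(c1ccccc1)C(C)(C)C)O | intermediate
16 | 2,2,4,4-tetramethylpentan-3-imine | CC(C)(C)C(=N)C(C)(C)C | starting material
17 | 3,3-di-tert-butyloxaziridine | CC(C)(C)C1(NO1)C(C)(C)C | intermediate
18 | (2R,3S,6R)-3,6-bis(aminooxy)-8-(tert-butyldiphenylsilyloxy)-2,6-dimethyl-1-(trityloxy)octane | C[C@H](COC(c1ccccc1)(c1ccccc1)c1ccccc1)[C@@H](ON)CC[C@](C)(CCO[Si](c1ccccc1)(c1ccccc1)C(C)(C)C)ON | intermediate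
19 | (diacetoxyiodo)benzene | CC(=O)OI(OC(C)=O)c1ccccc1 | starting material
20 | eight-membered cyclic 1,2-dialkoxyhydrazine (1,4,2,3-dioxadiazocane), substituents as in 23 | C[C@H](COC(c1ccccc1)(c1ccccc1)c1ccccc1)[C@@H]1CC[C@](C)(CCO[Si](c2ccccc2)(c2ccccc2)C(C)(C)C)ONNO1 | intermediate
21 | eight-membered cyclic cis-hyponitrite (tetrahydro-1,4,2,3-dioxadiazocine), substituents as in 23 | C[C@H](COC(c1ccccc1)(c1ccccc1)c1ccccc1)[C@@H]1CC[C@](C)(CCO[Si](c2ccccc2)(c2ccccc2)C(C)(C)C)O/N=N\O1 | intermediate
22 | C3,C6-dioxyl biradical (singlet pair) | C[C@H](COC(c1ccccc1)(c1ccccc1)c1ccccc1)[C@@H]([O])CC[C@](C)(CCO[Si](c1ccccc1)(c1ccccc1)C(C)(C)C)[O] | intermediate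
23 | (3S,6R)-6-[2-(tert-butyldiphenylsilyloxy)ethyl]-6-methyl-3-[(2R)-1-(trityloxy)propan-2-yl]-1,2-dioxane | C[C@H](COC(c1ccccc1)(c1ccccc1)c1ccccc1)[C@@H]1CC[C@](C)(CCO[Si](c2ccccc2)(c2ccccc2)C(C)(C)C)OO1 | intermediate
24 | (3S,6R)-6-(2-hydroxyethyl)-6-methyl-3-[(2R)-1-(trityloxy)propan-2-yl]-1,2-dioxane | C[C@H](COC(c1ccccc1)(c1ccccc1)c1ccccc1)[C@@H]1CC[C@](C)(CCO)OO1 | intermediate
25 | (3S,6R)-6-(2-bromoethyl)-6-methyl-3-[(2R)-1-(trityloxy)propan-2-yl]-1,2-dioxane | C[C@H](COC(c1ccccc1)(c1ccccc1)c1ccccc1)[C@@H]1CC[C@](C)(CCBr)OO1 | intermediate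
26 | 2,2-dimethylcyclohexanone | CC1(C)CCCCC1=O | starting material
27 | methyl 3,3-dimethyl-2-oxocyclohexane-1-carboxylate (enolisable, racemic) | COC(=O)C1CCCC(C)(C)C1=O | intermediate
28 | methyl 3,3-dimethyl-2-(trifluoromethylsulfonyloxy)cyclohex-1-ene-1-carboxylate | COC(=O)C1=C(OS(=O)(=O)C(F)(F)F)C(C)(C)CCC1 | intermediate
29 | (4-bromobut-1-yn-1-yl)trimethylsilane | C[Si](C)(C)C#CCCBr | starting material
30 | [4-(trimethylsilyl)but-3-yn-1-yl]zinc bromide | C[Si](C)(C)C#CCC[Zn]Br | intermediate
31 | methyl 3,3-dimethyl-2-[4-(trimethylsilyl)but-3-yn-1-yl]cyclohex-1-ene-1-carboxylate | COC(=O)C1=C(CCC#C[Si](C)(C)C)C(C)(C)CCC1 | intermediate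
32 | methyl 2-(but-3-yn-1-yl)-3,3-dimethylcyclohex-1-ene-1-carboxylate | COC(=O)C1=C(CCC#C)C(C)(C)CCC1 | intermediate
33 | [2-(but-3-yn-1-yl)-3,3-dimethylcyclohex-1-en-1-yl]methanol | OCC1=C(CCC#C)C(C)(C)CCC1 | intermediate
34 | [2-(but-3-yn-1-yl)-3,3-dimethylcyclohex-1-en-1-yl]methyl diethyl phosphate | CCOP(=O)(OCC)OCC1=C(CCC#C)C(C)(C)CCC1 | intermediate
35 | bis(pinacolato)diboron | CC1(C)OB(OC1(C)C)B1OC(C)(C)C(C)(C)O1 | starting material
36 | (Z)-exocyclic alkenyl pinacol boronate of the bicycle (boron cis to the ring-B CH2 on ring A) | CC1(C)OB(/C=C2/CCC3=C(CCCC3(C)C)C2)OC1(C)C | intermediate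
37 | (3S,6S)-coupled dioxane, C1 trityl ether, Z alkene | C[C@H](COC(c1ccccc1)(c1ccccc1)c1ccccc1)[C@@H]1CC[C@](C)(CC/C=C2/CCC3=C(CCCC3(C)C)C2)OO1 | intermediate
38 | (2R,3S,6S)-C1 primary alcohol | C[C@H](CO)[C@@H]1CC[C@](C)(CC/C=C2/CCC3=C(CCCC3(C)C)C2)OO1 | intermediate
39 | (2S,3S,6S)-C1 aldehyde | C[C@H](C=O)[C@@H]1CC[C@](C)(CC/C=C2/CCC3=C(CCCC3(C)C)C2)OO1 | intermediate
40 | CNP0223199.2, (2S,3S,6S,9Z)-acid | C[C@H](C(=O)O)[C@@H]1CC[C@](C)(CC/C=C2/CCC3=C(CCCC3(C)C)C2)OO1 | target

**Totals**
Total step count: 22.
Longest linear sequence: 14 steps (steps 1–7, 9–12, 20–22). The bicycle branch (steps 13–19) and the reagent step 8 run in parallel.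

**The three steps most likely to fail**

**Step 10.**
- What may go wrong: the oxidation may join nitrogen atoms of different molecules or divert an N-iodanyl intermediate towards nitroso or oxime products. After loss of N2 the oxyl pair may also fragment by beta-scission at C6, or disproportionate by hydrogen transfer from C3, instead of collapsing.
- Fallback: known chemistry, intramolecular SN2 alkylation of a tertiary hydroperoxide. It sets out from aldehyde 7 and comes back at dioxane 23.
- Brown crotylboration of 7 with the Z-crotylborane made from cis-but-2-ene and (−)-Ipc2BOMe would give the syn homoallylic alcohol F1, the C3 epimer of 11, and MsCl with Et3N converts it into the mesylate F2.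
- Ethereal H2O2 with catalytic H2SO4 strips the triethylsilyl group and exchanges the tertiary C6 oxygen for a hydroperoxy group by way of the tertiary cation. This gives the hydroperoxide F3 as both C6 epimers.
- KOt-Bu in THF closes the ring by 6-exo-tet displacement of the mesylate with inversion at C3, and chromatography separates the wanted vinyl dioxane F4 from its C6 epimer.
- Ozonolysis with NaBH4 work-up gives the dioxane alcohol F5, and tritylation as in step 7 gives 23.
- Cost: the C6 configuration brought in with linalool is lost and has to be recovered by separation, while C2 and C3 keep the material enantiopure.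

**Step 20.**
- What may go wrong: transfer of the hindered trisubstituted alkenyl group from the pinacol boronate may be slow, so that beta-hydride elimination of the alkylpalladium, base-induced loss of HBr, or attack of phosphine or low-valent palladium on the O–O bond takes over.
- Fallback: the polarity is reversed to a B-alkyl Suzuki–Miyaura coupling. It sets out from bromide 25 and boronate 36 and comes back at 37.
- KOt-Bu in THF at 0 °C eliminates HBr from 25 to the vinyl dioxane F6, and 9-BBN adds to the vinyl group to give the alkylborane F7, which is used in solution.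
- Separately, 36 is treated with NaOH and then I2 in THF/H2O to give the alkenyl iodide F8 with retention of geometry.
- F7 and F8 are joined with PdCl2(dppf), AsPh3 and Cs2CO3 in DMF/THF/H2O at rt, a mild-base coupling in which oxidative addition takes place at an sp2 carbon.

**Step 19.**
- What may go wrong: the boryl-copper species may substitute the allylic phosphate directly, the alkenyl-copper may be protonated by the acidic alkyne C–H before it cyclises, or borylcupration may take the opposite regiochemistry and leave no path to ring B.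
- Fallback: boron installation and ring closure are split between two other metals. It sets out from phosphate 34 and diboron 35 and comes back at 36.
- Pt(PPh3)4-catalysed syn diboration of the alkyne (DMF, 80 °C) gives the cis-1,2-diborylalkene F9.
- Pd(PPh3)4 with aq K3PO4 in THF then ionises the allylic phosphate and couples the allyl terminus with the internal C–B bond, favoured because it closes the six-membered rather than a seven-membered ring. The terminal boronate is left cis to the new C–C bond.

**Further compounds**
F1 | step 10 | (3R,4R,7R)-9-(tert-butyldiphenylsilyloxy)-3,7-dimethyl-7-(triethylsilyloxy)non-1-en-4-ol (syn) | C[C@H](C=C)[C@H](O)CC[C@](C)(CCO[Si](c1ccccc1)(c1ccccc1)C(C)(C)C)O[Si](CC)(CC)CC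
F2 | step 10 | methanesulfonate of F1 | C[C@H](C=C)[C@H](OS(C)(=O)=O)CC[C@](C)(CCO[Si](c1ccccc1)(c1ccccc1)C(C)(C)C)O[Si](CC)(CC)CC
F3 | step 10 | (3R,4R)-9-(tert-butyldiphenylsilyloxy)-7-hydroperoxy-3,7-dimethylnon-1-en-4-yl methanesulfonate, both C7 epimers | C[C@H](C=C)[C@H](OS(C)(=O)=O)CCC(C)(CCO[Si](c1ccccc1)(c1ccccc1)C(C)(C)C)OO
F4 | step 10 | (3S,6R)-3-[(2R)-but-3-en-2-yl]-6-[2-(tert-butyldiphenylsilyloxy)ethyl]-6-methyl-1,2-dioxane | C[C@H](C=C)[C@@H]1CC[C@](C)(CCO[Si](c2ccccc2)(c2ccccc2)C(C)(C)C)OO1
F5 | step 10 | (2R)-2-{(3S,6R)-6-[2-(tert-butyldiphenylsilyloxy)ethyl]-6-methyl-1,2-dioxan-3-yl}propan-1-ol | C[C@H](CO)[C@@H]1CC[C@](C)(CCO[Si](c2ccccc2)(c2ccccc2)C(C)(C)C)OO1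
F6 | step 20 | (3S,6R)-6-ethenyl-6-methyl-3-[(2R)-1-(trityloxy)propan-2-yl]-1,2-dioxane | C[C@H](COC(c1ccccc1)(c1ccccc1)c1ccccc1)[C@@H]1CC[C@](C)(C=C)OO1
F7 | step 20 | B-alkyl-9-BBN adduct of F6 (boron on C8) | C[C@H](COC(c1ccccc1)(c1ccccc1)c1ccccc1)[C@@H]1CC[C@](C)(CCB2C3CCCC2CCC3)OO1
F8 | step 20 | (Z)-2-(iodomethylidene)-5,5-dimethyl-1,2,3,4,5,6,7,8-octahydronaphthalene | I/C=C1/CCC2=C(CCCC2(C)C)C1
F9 | step 19 | diethyl {2-[3,4-bis(pinacolboryl)but-3-en-1-yl]-3,3-dimethylcyclohex-1-en-1-yl}methyl phosphate, boron atoms cis | CCOP(=O)(OCC)OCC1=C(CC/C(B2OC(C)(C)C(C)(C)O2)=C/B2OC(C)(C)C(C)(C)O2)C(C)(C)CCC1
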